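# Proposed synthesis of CNP0167461.3 by chromium-mediated butenolide allylation at C7–C8

Remark on the chemistry: atoms carry germacrane numbers throughout (ring C1–C10, lactone C11–C13 with its oxygen on C6, C14 on C10, C15 on C4). The C8 acyl group is taken exactly as drawn, (2S,3R), which has its two methyl groups cis and is therefore the epoxide of the E acid (tiglic series), not of angelic acid.

## Analysis of the target

The target is a heliangolide-type germacranolide: a ten-membered carbocycle fused through C6 and C7 to an α-methylene-γ-butyrolactone. The ring carries a Z trisubstituted alkene at C4=C5, a trans epoxide at C1–C10 (1R,10R), an isovalerate at C3 (S) and a (2S,3R)-2,3-dimethyloxirane-2-carboxylate at C8 (R). C6 (R), C7 (R) and C8 (R) are contiguous: the lactone is trans-fused and the C8 oxygen lies cis to the C7–C11 bond. C3 is related to C6 only across the Z alkene, and the epoxide carbons are related to the rest only across the ring. Sensitive groups are the exocyclic enoate (a Michael acceptor that migrates into conjugation under base), two acid-labile epoxides, the allylic C–O bonds at C3 and C6, and the base-labile C6–H once the butenolide is present. The difficulty is to close a strained ten-membered ring that holds one E and one Z trisubstituted double bond while three contiguous stereocentres, two different esters and the methylene lactone are put in place. The strategy rests on C7 being the β-carbon and C11=C13 the α-methylene of the lactone while C8 is a carbinol. C7–C8 is therefore the bond formed when the allylmetal of a 3-(halomethyl)butenolide adds through its γ-carbon to a C8 aldehyde.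

## Retrosynthetic reasoning

**32 to 31 (C1–O and C10–O).** The ring epoxide is removed first. In 31 the C1=C10 bond is the only electron-rich alkene: C4=C5 carries two allylic acyloxy groups and C11=C13 is conjugated. An electrophilic oxidant should therefore touch nothing else, and no ring epoxide has to survive organometallic or redox steps. The forward reaction must attack the outer face of the E alkene in the conformer that holds C14 on the β-face, to give (1R,10R).

**31 to 27 and 30 (C8–O, with inversion).** The closed chair transition state of the ring closure is expected to give the 8S alcohol 27, not the 8R configuration the ester needs. The ester bond is therefore cut as an SN2 displacement: activation of the C8 hydroxyl of 27 and attack by the carboxylate of 30 acylates and inverts C8 in one operation. The one centre that the ring closure sets the other way round thus costs no extra step.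

**30 to 29 to 28.** The oxirane acid 30 is the oxidation product of the primary epoxy alcohol 29, which comes from the E allylic alcohol 28 by tartrate-controlled epoxidation. The E geometry of 28 gives the cis relation of the two methyl groups and the tartrate the absolute configuration.

**27 to 25 (C7–C8, the key disconnection).** Cutting C7–C8 opens the ten-membered ring and moves the double bond from C11=C13 to C7=C11, leaving the bromomethylbutenolide aldehyde 25. It is cut here because this single bond carries two stereocentres, the exocyclic methylene and the ring. The lactone and C6 are already present in 25, and the Z C4=C5 and E C1=C10 alkenes fold the chain. The forward step must form the allylchromium 26 and make it add through C7, on the lactone face opposite C5, to the tethered aldehyde.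

**25 to 21 (C8 and C13 oxidation states).** The aldehyde of 25 is β,γ-unsaturated and is made last, from alcohol 24. The allylic bromide comes from alcohol 22, so C13 and C8 need orthogonal protection. In 21 these are a silyl ether at C13 and a 4-methoxybenzyl ether at C8, removed in turn via 22, 23 and 24 under conditions the isovalerate, the butenolide and then the allylic bromide tolerate.

**21 to 16 and 6 (C3–O and C3–C4).** The isovalerate is put on the 3S alcohol 20. The C3–C4 bond is cut between the Z alkenyl iodide 16 and aldehyde 6, because a nickel/chromium coupling joins them without touching the butenolide and keeps the Z geometry. The coupling gives 18 without control at C3, so C3 is set afterwards by oxidation to enone 19 and catalyst-controlled reduction to 20.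

**16 to 9 (C11–C13 and C7=C11).** The protected hydroxymethylbutenolide 16 comes from the saturated lactone 9 through selenide 11, its hydroxymethylated form 13 and selenoxide elimination to 15. The unsaturation is introduced only after the alkene at C4=C5 exists, because a butenolide with an aldehyde on C6 would not hold its stereocentre.

**9 to 7 (C4=C5).** The Z iodoalkene of 9 is traced to aldehyde 8 by a Z-selective α-iodoalkylidene Wittig reaction, and 8 to the chiral-pool lactone alcohol 7, which supplies C6 in the right absolute configuration.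

**6 to 1 (C1–C2 and C10–C14).** Aldehyde 6 comes from alcohol 5, whose E trisubstituted alkene arises by syn carboalumination of alkyne 2 followed by hydroxyethylation of the alkenyl aluminate. Alkyne 2 is the protected form of butynol 1.

## Alternatives that were turned down

**Alternative 1:** The ring is opened at C2–C3 and C1–O, with C3 as a nitrile oxide carbon and C1=C2 as a vinyl group on the C10 carbinol. In the forward step, oxidation of the enal oxime A1 gives a conjugated nitrile oxide that adds across the vinyl group, oxygen to C1, to give the isoxazoline-bridged lactone A2 and with it the ten-membered ring.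
- For it: two bonds form without a metal, and the C3 carbonyl and the C1 oxygen arrive masked in one heterocycle. The C10 carbinol is made in acyclic chemistry, so the oxygen pattern of the later epoxide does not depend on the conformation of a macrocycle. On this point it is stronger than the chosen route, whose last step relies on conformational control. The chosen route offers instead an epoxidation that is the final step and needs no functional-group surgery.
- Against it: the cycloaddition must place the C3=N bond at a bridgehead of a ten-membered ring and reach the alkene through a short, stiff tether, so dimerisation of the dipole is the expected competitor. C1 is set without control.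
- After A2 the N–O bond must be cleaved, the Z enone reduced selectively at C3, the 1,10-diol closed to the epoxide in the right sense, the lactone methylenated, and two silyl ethers exchanged for two different esters.
- Comparison: most of its steps come after the ring closure, whereas the chosen closure delivers ring, C7, C8 and the methylene lactone at once and is followed by two steps.

**Alternative 2:** Both ring alkenes are traced back to the σ-bonds C1–C4 and C5–C10 of a cyclobutane. In the forward step, heating the cis-anti-cis six-four-four tricyclic ketone A3 cleaves these two bonds and unfolds the ten-membered dienone A4 with C1=C10 and C4=C5.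
- For it: the medium ring is released rather than closed, driven by the strain of two four-membered rings, without high dilution, and the alkene geometries follow from the ring fusions. As a way of making the ring it is stronger than a macrocyclisation under dilution. The chosen route offers in exchange a ring closure that already carries every substituent.
- Against it: A4 holds only the C8 stereocentre. C3 is a bare methylene that would need an allylic oxidation in competition with C2, C15 is at the carboxylate level and must be reduced to a methyl group, and C7 lacks the three lactone carbons. The 1,5-diene can also undergo Cope rearrangement at the fragmentation temperature, and the ring-cis enone can isomerise.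
- Comparison: alkylation at C7, reduction at C6, lactonisation, methylenation, adjustment of C15 and oxygenation of C3 make the sequence far longer, with several selectivity problems the chosen route never meets.

**Alternative 3:** The C4=C5 double bond is replaced by a sulfone bridge between C4 and C5. In the forward step, base and a halogen source convert the eleven-membered cyclic sulfone A5 into an episulfone, which extrudes sulfur dioxide and contracts to the ten-membered diene A6.
- For it: the ring is first closed as a larger thioether by simple alkylation at sulfur and only then contracted. C3, C6, C7 and C8 are all set in acyclic chemistry, so C8 arrives with the configuration of the target. On this point it is stronger than the chosen route, which must invert C8. The chosen route answers this by making the inversion part of the esterification.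
- Against it: the carbanions at C4 and C5 each have a β-oxygen substituent (on C3 and on C6), so β-elimination competes directly with the 1,3-closure. The geometry of a trisubstituted alkene formed by this contraction inside a ten-membered ring is not secured towards Z.
- After A6 two 4-methoxybenzyl ethers must be removed, C12 oxidised, the lactone closed and methylenated, and two silyl ethers exchanged selectively for two different esters before the epoxidation.
- Comparison: this is again a long end game, against two steps after the chosen key step.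

Key step: step 18

## Route

Step 1
Reactants: 1 but-3-yn-1-ol
Product: 2 1-[(but-3-yn-1-yloxy)methyl]-4-methoxybenzene
Conditions: NaH, 4-methoxybenzyl chloride, Bu4NI (cat.), THF, 0 °C to rt
Reagents that add atoms: 4-methoxybenzyl chloride, COc1ccc(CCl)cc1
Why: Williamson etherification; the alkoxide is formed selectively because the alcohol is far more acidic than the alkyne C–H, and the 4-methoxybenzyl ether later comes off oxidatively in the presence of an allylic bromide.

Step 2
Reactants: 2 1-[(but-3-yn-1-yloxy)methyl]-4-methoxybenzene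
Product: 5 (3E)-6-[(4-methoxybenzyl)oxy]-4-methylhex-3-en-1-ol, via alkenyldimethylalane 3 (not isolated), via lithium alkenylaluminate 4 (not isolated)
Conditions: Me3Al, Cp2ZrCl2, CH2Cl2, 0 °C to rt; evaporate; n-BuLi, hexane, −30 °C; oxirane, THF, −30 °C to rt; aq. potassium sodium tartrate
Reagents that add atoms: trimethylaluminium, C[Al](C)C; oxirane, C1CO1
Why: Negishi zirconium-catalysed carboalumination adds methyl and aluminium syn across the terminal alkyne (methyl to the internal carbon), which fixes the E geometry of C1=C10; the aluminate formed with n-BuLi opens oxirane with retention of alkene geometry and supplies C2 and C3.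

Step 3
Reactants: 5 (3E)-6-[(4-methoxybenzyl)oxy]-4-methylhex-3-en-1-ol
Product: 6 (3E)-6-[(4-methoxybenzyl)oxy]-4-methylhex-3-enal
Conditions: Dess–Martin periodinane, NaHCO3, CH2Cl2, 0 °C; used at once
Reagents that add atoms: none
Why: Dess–Martin oxidation under buffered, non-basic conditions gives the β,γ-unsaturated aldehyde without moving the double bond into conjugation.

Step 4
Reactants: 7 (5S)-5-(hydroxymethyl)dihydrofuran-2(3H)-one
Product: 8 (2S)-5-oxotetrahydrofuran-2-carbaldehyde
Conditions: (COCl)2, DMSO, CH2Cl2, −78 °C; iPr2NEt, −78 to −40 °C; used crude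
Reagents that add atoms: none
Why: Swern oxidation; the hindered amine and low temperature keep the α-oxygenated stereocentre (the future C6) intact, and the saturated lactone has no vinylogous acidity at this carbon.

Step 5
Reactants: 8 (2S)-5-oxotetrahydrofuran-2-carbaldehyde
Product: 9 (5S)-5-[(1Z)-2-iodoprop-1-en-1-yl]dihydrofuran-2(3H)-one
Conditions: [Ph3PEt]I, n-BuLi, THF, rt; I2, −78 °C; NaN(SiMe3)2, −20 °C; then 8, −78 to −20 °C
Reagents that add atoms: ethyltriphenylphosphonium iodide, CC[P+](c1ccccc1)(c1ccccc1)c1ccccc1.[I-]; iodine, II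
Why: Stork–Zhao-type Wittig olefination with the α-iodoethylidene ylide; kinetic oxaphosphetane formation places iodine cis to the lactone carbon, giving the Z iodoalkene that carries C4 and C15 with the geometry needed for C4=C5.

Step 6
Reactants: 9 (5S)-5-[(1Z)-2-iodoprop-1-en-1-yl]dihydrofuran-2(3H)-one
Product: 11 (5S)-5-[(1Z)-2-iodoprop-1-en-1-yl]-3-(phenylselanyl)dihydrofuran-2(3H)-one (both C3 epimers), via lithium enolate 10 (not isolated)
Conditions: LiN(iPr)2, THF, −78 °C; PhSeBr, −78 °C
Reagents that add atoms: phenylselanyl bromide, Br[Se]c1ccccc1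
Why: Lactone enolate selenenylation; at −78 °C the amide base deprotonates only the lactone α-carbon and leaves the alkenyl iodide untouched, and the new centre is removed again in step 8.

Step 7
Reactants: 11 (5S)-5-[(1Z)-2-iodoprop-1-en-1-yl]-3-(phenylselanyl)dihydrofuran-2(3H)-one
Product: 13 (5S)-3-(hydroxymethyl)-5-[(1Z)-2-iodoprop-1-en-1-yl]-3-(phenylselanyl)dihydrofuran-2(3H)-one (both C3 epimers), via lithium enolate 12 (not isolated)
Conditions: LiN(iPr)2, THF, −78 °C; CH2O (gas), −78 °C; AcOH
Reagents that add atoms: formaldehyde, C=O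
Why: Aldol addition of the selenium-stabilised enolate to monomeric formaldehyde introduces C13; the acidic quench at low temperature prevents retro-aldol cleavage.

Step 8
Reactants: 13 (5S)-3-(hydroxymethyl)-5-[(1Z)-2-iodoprop-1-en-1-yl]-3-(phenylselanyl)dihydrofuran-2(3H)-one
Product: 15 (5S)-3-(hydroxymethyl)-5-[(1Z)-2-iodoprop-1-en-1-yl]furan-2(5H)-one, via selenoxide 14 (not isolated)
Conditions: 30% H2O2, pyridine, CH2Cl2, 0 °C to rt
Reagents that add atoms: none
Why: Selenoxide syn-elimination; elimination runs towards the ring methylene and not towards the carbinol carbon (which would give an enol), so the C7=C11 butenolide with the hydroxymethyl group is formed under conditions too mild to epimerise C6.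

Step 9
Reactants: 15 (5S)-3-(hydroxymethyl)-5-[(1Z)-2-iodoprop-1-en-1-yl]furan-2(5H)-one
Product: 16 (5S)-3-{[(tert-butyldimethylsilyl)oxy]methyl}-5-[(1Z)-2-iodoprop-1-en-1-yl]furan-2(5H)-one
Conditions: TBSCl, imidazole, CH2Cl2, 0 °C
Reagents that add atoms: tert-butyldimethylsilyl chloride, CC(C)(C)[Si](C)(C)Cl
Why: Silylation of the primary allylic alcohol masks C13–OH through the coupling and redox steps; the silyl ether is orthogonal to the 4-methoxybenzyl ether at C8.

Step 10
Reactants: 16 (5S)-3-{[(tert-butyldimethylsilyl)oxy]methyl}-5-[(1Z)-2-iodoprop-1-en-1-yl]furan-2(5H)-one; 6 (3E)-6-[(4-methoxybenzyl)oxy]-4-methylhex-3-enal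
Product: 18 (5R)-3-{[(tert-butyldimethylsilyl)oxy]methyl}-5-[(1Z,5E)-3-hydroxy-8-[(4-methoxybenzyl)oxy]-2,6-dimethylocta-1,5-dien-1-yl]furan-2(5H)-one (both C3 carbinol epimers), via alkenylchromium dichloride 17 (not isolated)
Conditions: CrCl2, NiCl2 (cat.), DMSO, rt
Reagents that add atoms: none
Why: Nozaki–Hiyama–Kishi coupling; nickel-catalysed activation of the C–I bond and transfer to trivalent chromium gives 17 with retention of the Z geometry, and this reagent adds only to the aldehyde, leaving butenolide and silyl ether alone; C3 forms without control and is set in steps 11 and 12.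

Step 11
Reactants: 18 (5R)-3-{[(tert-butyldimethylsilyl)oxy]methyl}-5-[(1Z,5E)-3-hydroxy-8-[(4-methoxybenzyl)oxy]-2,6-dimethylocta-1,5-dien-1-yl]furan-2(5H)-one
Product: 19 (5R)-3-{[(tert-butyldimethylsilyl)oxy]methyl}-5-[(1Z,5E)-8-[(4-methoxybenzyl)oxy]-2,6-dimethyl-3-oxoocta-1,5-dien-1-yl]furan-2(5H)-one
Conditions: Dess–Martin periodinane, NaHCO3, CH2Cl2, 0 °C
Reagents that add atoms: none
Why: Dess–Martin oxidation of the allylic alcohol; the neutral buffered medium avoids Z to E isomerisation of the enone, migration of the C1=C10 bond and deprotonation at C6.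

Step 12
Reactants: 19 (5R)-3-{[(tert-butyldimethylsilyl)oxy]methyl}-5-[(1Z,5E)-8-[(4-methoxybenzyl)oxy]-2,6-dimethyl-3-oxoocta-1,5-dien-1-yl]furan-2(5H)-one
Product: 20 (5R)-3-{[(tert-butyldimethylsilyl)oxy]methyl}-5-[(1Z,3S,5E)-3-hydroxy-8-[(4-methoxybenzyl)oxy]-2,6-dimethylocta-1,5-dien-1-yl]furan-2(5H)-one
Conditions: (R)-2-methyl-CBS-oxazaborolidine (cat.), catecholborane, toluene, −78 °C
Reagents that add atoms: none
Why: Corey–Bakshi–Shibata reduction; the ketone binds the catalyst with the α-branched alkenyl group as the large substituent and the C2 methylene as the small one, so the (R)-catalyst delivers hydride to the face that gives the 3S alcohol, and catecholborane at −78 °C leaves lactone, enoate and alkenes untouched.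

Step 13
Reactants: 20 (5R)-3-{[(tert-butyldimethylsilyl)oxy]methyl}-5-[(1Z,3S,5E)-3-hydroxy-8-[(4-methoxybenzyl)oxy]-2,6-dimethylocta-1,5-dien-1-yl]furan-2(5H)-one
Product: 21 (1Z,3S,5E)-1-[(2R)-4-{[(tert-butyldimethylsilyl)oxy]methyl}-5-oxo-2,5-dihydrofuran-2-yl]-8-[(4-methoxybenzyl)oxy]-2,6-dimethylocta-1,5-dien-3-yl 3-methylbutanoate
Conditions: 3-methylbutanoyl chloride, pyridine, DMAP (cat.), CH2Cl2, 0 °C
Reagents that add atoms: 3-methylbutanoyl chloride, CC(C)CC(Cl)=O
Why: Acylation of the secondary allylic alcohol with retention; pyridine is too weak a base to deprotonate C6 of the butenolide.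

Step 14
Reactants: 21 (1Z,3S,5E)-1-[(2R)-4-{[(tert-butyldimethylsilyl)oxy]methyl}-5-oxo-2,5-dihydrofuran-2-yl]-8-[(4-methoxybenzyl)oxy]-2,6-dimethylocta-1,5-dien-3-yl 3-methylbutanoate
Product: 22 (1Z,3S,5E)-1-[(2R)-4-(hydroxymethyl)-5-oxo-2,5-dihydrofuran-2-yl]-8-[(4-methoxybenzyl)oxy]-2,6-dimethylocta-1,5-dien-3-yl 3-methylbutanoate
Conditions: HF·pyridine, pyridine, THF, 0 °C
Reagents that add atoms: none
Why: Fluoride-mediated desilylation of the primary silyl ether under buffered acidic conditions, which spare the ester, the 4-methoxybenzyl ether and the base-sensitive butenolide.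

Step 15
Reactants: 22 (1Z,3S,5E)-1-[(2R)-4-(hydroxymethyl)-5-oxo-2,5-dihydrofuran-2-yl]-8-[(4-methoxybenzyl)oxy]-2,6-dimethylocta-1,5-dien-3-yl 3-methylbutanoate
Product: 23 (1Z,3S,5E)-1-[(2R)-4-(bromomethyl)-5-oxo-2,5-dihydrofuran-2-yl]-8-[(4-methoxybenzyl)oxy]-2,6-dimethylocta-1,5-dien-3-yl 3-methylbutanoate
Conditions: CBr4, PPh3, CH2Cl2, 0 °C
Reagents that add atoms: carbon tetrabromide, BrC(Br)(Br)Br
Why: Appel bromination of the primary allylic alcohol under neutral conditions; the phosphine is consumed by CBr4 faster than it can add to the butenolide.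

Step 16
Reactants: 23 (1Z,3S,5E)-1-[(2R)-4-(bromomethyl)-5-oxo-2,5-dihydrofuran-2-yl]-8-[(4-methoxybenzyl)oxy]-2,6-dimethylocta-1,5-dien-3-yl 3-methylbutanoate
Product: 24 (1Z,3S,5E)-1-[(2R)-4-(bromomethyl)-5-oxo-2,5-dihydrofuran-2-yl]-8-hydroxy-2,6-dimethylocta-1,5-dien-3-yl 3-methylbutanoate
Conditions: DDQ, CH2Cl2/aq. sodium phosphate buffer (pH 7), 0 °C
Reagents that add atoms: none
Why: Oxidative cleavage of the 4-methoxybenzyl ether by hydride abstraction and hydrolysis; the neutral medium has no nucleophile or base that could attack the allylic bromide.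

Step 17
Reactants: 24 (1Z,3S,5E)-1-[(2R)-4-(bromomethyl)-5-oxo-2,5-dihydrofuran-2-yl]-8-hydroxy-2,6-dimethylocta-1,5-dien-3-yl 3-methylbutanoate
Product: 25 (1Z,3S,5E)-1-[(2R)-4-(bromomethyl)-5-oxo-2,5-dihydrofuran-2-yl]-2,6-dimethyl-8-oxoocta-1,5-dien-3-yl 3-methylbutanoate
Conditions: Dess–Martin periodinane, NaHCO3, CH2Cl2, 0 °C; used at once
Reagents that add atoms: none
Why: Dess–Martin oxidation tolerates the allylic bromide and gives the β,γ-unsaturated C8 aldehyde without base, so the C1=C10 bond stays in place.

Step 18
Reactants: 25 (1Z,3S,5E)-1-[(2R)-4-(bromomethyl)-5-oxo-2,5-dihydrofuran-2-yl]-2,6-dimethyl-8-oxoocta-1,5-dien-3-yl 3-methylbutanoate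
Product: 27 (3aR,4S,6E,9S,10Z,11aR)-4-hydroxy-6,10-dimethyl-3-methylidene-2-oxo-2,3,3a,4,5,8,9,11a-octahydrocyclodeca[b]furan-9-yl 3-methylbutanoate (germacrane numbering 3S,6R,7R,8S), via allylchromium dichloride 26 (not isolated)
Conditions: CrCl2 (excess), THF, rt, slow addition of 25 by syringe pump (high dilution)
Reagents that add atoms: none
Why: Two equivalents of CrCl2 insert into the allylic C13–Br bond to give the σ-allyl species 26 of trivalent chromium, which adds to the tethered aldehyde through its γ-carbon C7 in a closed six-membered Zimmerman–Traxler transition state (Cr–C13–C11=C7···C8=O), forming C7–C8 and regenerating the C11=C13 methylene; this is the intramolecular Nozaki–Hiyama allylation known for ω-formyl 2-(bromomethyl)enoates, applied to a cyclic member of that class. The ten-membered carbocycle closes in a 10-exo-trig mode at the aldehyde carbon, the nucleophile reacting with allylic transposition. C7 is controlled by C6: the seven-atom tether cannot bridge C5 and C8 on the same lactone face, so the aldehyde reaches C7 only on the face opposite the C5 substituent, which gives the trans-fused (6R,7R) lactone. C8 is controlled by the chair: the ring double bond holds C6 trans to the CH2Cr group, as in an E-crotyl reagent, and the tether carbon C9 takes the pseudo-equatorial position anti to C11, the only staggered arrangement from which the chain can pass round the C6–C7 edge to C5, so the anti adduct with H7 and H8 antiperiplanar, the 8S alcohol, is expected. The step needs γ- over α-attack, which the cyclic transition state secures (α-attack would give a twelve-membered ring). It needs ring closure over oligomerisation, which slow addition at high dilution and the folding imposed by the Z C4=C5 and E C1=C10 alkenes secure. It also needs the allylic ester, the enoate and the β,γ-unsaturated aldehyde to survive, and all are inert to CrCl2 under neutral conditions.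

Step 19
Reactants: 28 (2E)-2-methylbut-2-en-1-ol
Product: 29 [(2R,3R)-2,3-dimethyloxiran-2-yl]methanol
Conditions: Ti(OiPr)4, D-(−)-diisopropyl tartrate, t-BuOOH, 4 Å molecular sieves, CH2Cl2, −20 °C
Reagents that add atoms: tert-butyl hydroperoxide, CC(C)(C)OO
Why: Sharpless asymmetric epoxidation; the D-(−)-tartrate delivers oxygen to the face of the E allylic alcohol that gives the (2R,3R) epoxy alcohol (the mirror image of the product of the natural tartrate), and syn addition keeps the two methyl groups cis.

Step 20
Reactants: 29 [(2R,3R)-2,3-dimethyloxiran-2-yl]methanol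
Product: 30 (2S,3R)-2,3-dimethyloxirane-2-carboxylic acid
Conditions: RuCl3 (cat.), NaIO4, CCl4/MeCN/H2O, rt
Reagents that add atoms: water, O
Why: Ruthenium tetroxide oxidation of the primary alcohol through the aldehyde hydrate leaves the oxirane and both stereocentres untouched; the descriptor at C2 changes from R to S only because the carboxyl group outranks the ring carbon.

Step 21
Reactants: 27 (3aR,4S,6E,9S,10Z,11aR)-4-hydroxy-6,10-dimethyl-3-methylidene-2-oxo-2,3,3a,4,5,8,9,11a-octahydrocyclodeca[b]furan-9-yl 3-methylbutanoate; 30 (2S,3R)-2,3-dimethyloxirane-2-carboxylic acid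
Product: 31 (3aR,4R,6E,9S,10Z,11aR)-6,10-dimethyl-3-methylidene-9-[(3-methylbutanoyl)oxy]-2-oxo-2,3,3a,4,5,8,9,11a-octahydrocyclodeca[b]furan-4-yl (2S,3R)-2,3-dimethyloxirane-2-carboxylate
Conditions: PPh3, DIAD, toluene, 0 °C (betaine preformed), then 27 and 30, 0 °C to rt
Reagents that add atoms: none
Why: Mitsunobu esterification; the C8 hydroxyl becomes an oxyphosphonium leaving group that the carboxylate of 30 displaces by SN2 with inversion, turning the 8S alcohol into the 8R ester, and preforming the betaine keeps free phosphine away from the methylene lactone.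

Step 22
Reactants: 31 (3aR,4R,6E,9S,10Z,11aR)-6,10-dimethyl-3-methylidene-9-[(3-methylbutanoyl)oxy]-2-oxo-2,3,3a,4,5,8,9,11a-octahydrocyclodeca[b]furan-4-yl (2S,3R)-2,3-dimethyloxirane-2-carboxylate
Product: 32 CNP0167461.3, the (1R,10R)-1,10-epoxide of 31 (germacrane numbering 1R,3S,6R,7R,8R,10R; acyl group 2S,3R)
Conditions: mCPBA, NaHCO3, CH2Cl2, 0 °C
Reagents that add atoms: 3-chloroperoxybenzoic acid, OOC(=O)c1cccc(Cl)c1
Why: Prilezhaev epoxidation; C1=C10 is the only electron-rich alkene, since C4=C5 is deactivated by two allylic acyloxy groups and C11=C13 by conjugation. The peracid can reach only the outer face of the E alkene, and in the crossed conformation expected for this ring, with C14 on the β-face, that attack gives the trans (1R,10R) epoxide; the buffer protects both epoxides from acid.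

## Compound list

1 | but-3-yn-1-ol | C#CCCO | starting material
2 | 1-[(but-3-yn-1-yloxy)methyl]-4-methoxybenzene | C#CCCOCc1ccc(OC)cc1 | intermediate
3 | dimethyl{(1E)-4-[(4-methoxybenzyl)oxy]-2-methylbut-1-en-1-yl}alumane | C[Al](C)/C=C(\C)CCOCc1ccc(OC)cc1 | intermediate (not isolated)
4 | lithium butyl(dimethyl){(1E)-4-[(4-methoxybenzyl)oxy]-2-methylbut-1-en-1-yl}aluminate | [Li+].CCCC[Al-](C)(C)/C=C(\C)CCOCc1ccc(OC)cc1 | intermediate (not isolated)
5 | (3E)-6-[(4-methoxybenzyl)oxy]-4-methylhex-3-en-1-ol | OCC/C=C(\C)CCOCc1ccc(OC)cc1 | intermediate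
6 | (3E)-6-[(4-methoxybenzyl)oxy]-4-methylhex-3-enal | O=CC/C=C(\C)CCOCc1ccc(OC)cc1 | intermediate
7 | (5S)-5-(hydroxymethyl)dihydrofuran-2(3H)-one | O=C1CC[C@@H](CO)O1 | starting material
8 | (2S)-5-oxotetrahydrofuran-2-carbaldehyde | O=C1CC[C@@H](C=O)O1 | intermediate
9 | (5S)-5-[(1Z)-2-iodoprop-1-en-1-yl]dihydrofuran-2(3H)-one | O=C1CC[C@@H](/C=C(/C)I)O1 | intermediate
10 | lithium enolate of 9, lithium (5S)-5-[(1Z)-2-iodoprop-1-en-1-yl]-4,5-dihydrofuran-2-olate | [Li+].[O-]C1=CC[C@@H](/C=C(/C)I)O1 | intermediate (not isolated)
11 | (5S)-5-[(1Z)-2-iodoprop-1-en-1-yl]-3-(phenylselanyl)dihydrofuran-2(3H)-one, both C3 epimers | O=C1C([Se]c2ccccc2)C[C@@H](/C=C(/C)I)O1 | intermediate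
12 | lithium enolate of 11 | [Li+].[O-]C1=C([Se]c2ccccc2)C[C@@H](/C=C(/C)I)O1 | intermediate (not isolated)
13 | (5S)-3-(hydroxymethyl)-5-[(1Z)-2-iodoprop-1-en-1-yl]-3-(phenylselanyl)dihydrofuran-2(3H)-one, both C3 epimers | O=C1C(CO)([Se]c2ccccc2)C[C@@H](/C=C(/C)I)O1 | intermediate
14 | selenoxide of 13 | O=C1C(CO)([Se](=O)c2ccccc2)C[C@@H](/C=C(/C)I)O1 | intermediate (not isolated)
15 | (5S)-3-(hydroxymethyl)-5-[(1Z)-2-iodoprop-1-en-1-yl]furan-2(5H)-one | O=C1C(CO)=C[C@@H](/C=C(/C)I)O1 | intermediate
16 | (5S)-3-{[(tert-butyldimethylsilyl)oxy]methyl}-5-[(1Z)-2-iodoprop-1-en-1-yl]furan-2(5H)-one | O=C1C(CO[Si](C)(C)C(C)(C)C)=C[C@@H](/C=C(/C)I)O1 | intermediate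
17 | Z-alkenylchromium dichloride from 16 (trivalent chromium in place of iodine, C6 unchanged) | O=C1C(CO[Si](C)(C)C(C)(C)C)=C[C@@H](/C=C(/C)[Cr](Cl)Cl)O1 | intermediate (not isolated)
18 | (5R)-3-{[(tert-butyldimethylsilyl)oxy]methyl}-5-[(1Z,5E)-3-hydroxy-8-[(4-methoxybenzyl)oxy]-2,6-dimethylocta-1,5-dien-1-yl]furan-2(5H)-one, both C3 carbinol epimers | O=C1C(CO[Si](C)(C)C(C)(C)C)=C[C@@H](/C=C(/C)C(O)C/C=C(\C)CCOCc2ccc(OC)cc2)O1 | intermediate
19 | (5R)-3-{[(tert-butyldimethylsilyl)oxy]methyl}-5-[(1Z,5E)-8-[(4-methoxybenzyl)oxy]-2,6-dimethyl-3-oxoocta-1,5-dien-1-yl]furan-2(5H)-one | O=C1C(CO[Si](C)(C)C(C)(C)C)=C[C@@H](/C=C(/C)C(=O)C/C=C(\C)CCOCc2ccc(OC)cc2)O1 | intermediate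
20 | (5R)-3-{[(tert-butyldimethylsilyl)oxy]methyl}-5-[(1Z,3S,5E)-3-hydroxy-8-[(4-methoxybenzyl)oxy]-2,6-dimethylocta-1,5-dien-1-yl]furan-2(5H)-one | O=C1C(CO[Si](C)(C)C(C)(C)C)=C[C@@H](/C=C(/C)[C@@H](O)C/C=C(\C)CCOCc2ccc(OC)cc2)O1 | intermediate
21 | (1Z,3S,5E)-1-[(2R)-4-{[(tert-butyldimethylsilyl)oxy]methyl}-5-oxo-2,5-dihydrofuran-2-yl]-8-[(4-methoxybenzyl)oxy]-2,6-dimethylocta-1,5-dien-3-yl 3-methylbutanoate | O=C1C(CO[Si](C)(C)C(C)(C)C)=C[C@@H](/C=C(/C)[C@@H](OC(=O)CC(C)C)C/C=C(\C)CCOCc2ccc(OC)cc2)O1 | intermediate
22 | (1Z,3S,5E)-1-[(2R)-4-(hydroxymethyl)-5-oxo-2,5-dihydrofuran-2-yl]-8-[(4-methoxybenzyl)oxy]-2,6-dimethylocta-1,5-dien-3-yl 3-methylbutanoate | O=C1C(CO)=C[C@@H](/C=C(/C)[C@@H](OC(=O)CC(C)C)C/C=C(\C)CCOCc2ccc(OC)cc2)O1 | intermediate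
23 | (1Z,3S,5E)-1-[(2R)-4-(bromomethyl)-5-oxo-2,5-dihydrofuran-2-yl]-8-[(4-methoxybenzyl)oxy]-2,6-dimethylocta-1,5-dien-3-yl 3-methylbutanoate | O=C1C(CBr)=C[C@@H](/C=C(/C)[C@@H](OC(=O)CC(C)C)C/C=C(\C)CCOCc2ccc(OC)cc2)O1 | intermediate
24 | (1Z,3S,5E)-1-[(2R)-4-(bromomethyl)-5-oxo-2,5-dihydrofuran-2-yl]-8-hydroxy-2,6-dimethylocta-1,5-dien-3-yl 3-methylbutanoate | O=C1C(CBr)=C[C@@H](/C=C(/C)[C@@H](OC(=O)CC(C)C)C/C=C(\C)CCO)O1 | intermediate
25 | (1Z,3S,5E)-1-[(2R)-4-(bromomethyl)-5-oxo-2,5-dihydrofuran-2-yl]-2,6-dimethyl-8-oxoocta-1,5-dien-3-yl 3-methylbutanoate (precursor of the key step) | O=C1C(CBr)=C[C@@H](/C=C(/C)[C@@H](OC(=O)CC(C)C)C/C=C(\C)CC=O)O1 | intermediate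
26 | allylchromium dichloride from 25 (trivalent chromium on C13 in place of bromine) | O=C1C(C[Cr](Cl)Cl)=C[C@@H](/C=C(/C)[C@@H](OC(=O)CC(C)C)C/C=C(\C)CC=O)O1 | intermediate (not isolated)
27 | (3aR,4S,6E,9S,10Z,11aR)-4-hydroxy-6,10-dimethyl-3-methylidene-2-oxo-2,3,3a,4,5,8,9,11a-octahydrocyclodeca[b]furan-9-yl 3-methylbutanoate (8S alcohol, product of the key step) | C=C1C(=O)O[C@@H]2/C=C(/C)[C@@H](OC(=O)CC(C)C)C/C=C(\C)C[C@H](O)[C@@H]12 | intermediate
28 | (2E)-2-methylbut-2-en-1-ol | C/C=C(\C)CO | starting material
29 | [(2R,3R)-2,3-dimethyloxiran-2-yl]methanol | OC[C@@]1(C)O[C@@H]1C | intermediate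
30 | (2S,3R)-2,3-dimethyloxirane-2-carboxylic acid | OC(=O)[C@@]1(C)O[C@@H]1C | intermediate
31 | (3aR,4R,6E,9S,10Z,11aR)-6,10-dimethyl-3-methylidene-9-[(3-methylbutanoyl)oxy]-2-oxo-2,3,3a,4,5,8,9,11a-octahydrocyclodeca[b]furan-4-yl (2S,3R)-2,3-dimethyloxirane-2-carboxylate | C=C1C(=O)O[C@@H]2/C=C(/C)[C@@H](OC(=O)CC(C)C)C/C=C(\C)C[C@@H](OC(=O)[C@@]3(C)O[C@@H]3C)[C@@H]12 | intermediate
32 | CNP0167461.3, (1R,10R)-1,10-epoxide of 31 (germacrane numbering 1R,3S,6R,7R,8R,10R; acyl group 2S,3R) | C=C1C(=O)O[C@@H]2/C=C(/C)[C@@H](OC(=O)CC(C)C)C[C@H]3O[C@]3(C)C[C@@H](OC(=O)[C@@]3(C)O[C@@H]3C)[C@@H]12 | target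

## Step count and least certain steps

Total: 22 steps. Longest linear sequence: 17 steps (steps 4 to 18, then 21 and 22, from lactone alcohol 7). The linker (steps 1 to 3) and the acid (steps 19 and 20) are side branches.

**Step 18 (key step).** The course at the aldehyde carbon is the most likely point of failure. The normal chair preference and the constraint of the forming ring have not been tested against each other on this ring, so part or all of the adduct may arise through the chair with C9 pseudo-axial and carry the other C8 configuration. A second concern is that the strained ring closes slowly, so that 26 is lost to intermolecular addition or protonation; dilution answers that first. The fallback makes the end game independent of the C8 outcome. Setting out from 25, any 8R alcohol (3aR,4R,6E,9S,10Z,11aR)-4-hydroxy-6,10-dimethyl-3-methylidene-2-oxo-2,3,3a,4,5,8,9,11a-octahydrocyclodeca[b]furan-9-yl 3-methylbutanoate F1 is esterified with retention under Yamaguchi conditions (2,4,6-trichlorobenzoyl chloride, Et3N, DMAP, toluene) with acid 30. It rejoins the route at 31.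

**Step 21.** Elimination of the activated C8 oxygen towards C7 or C9 may compete with substitution, because the carbinol is flanked by an allylic methine and the nucleophile is a hindered carboxylate. Addition of phosphine to the methylene lactone is a further loss channel. The fallback separates activation from displacement and uses no phosphine. Setting out from 27, chloromethanesulfonyl chloride and pyridine give the C8 chloromethanesulfonate of 27 F2. Displacement with the caesium salt of 30 (Cs2CO3, 18-crown-6, toluene) inverts C8 and rejoins the route at 31.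

**Step 22.** The peracid may attack the wrong face of C1=C10, because the face exposed depends on which ring conformer reacts. Acid-induced transannular opening of the new epoxide is a lesser risk. The fallback epoxidises before the esterification and lets the C8 hydroxyl choose the reacting conformer. Setting out from 27, VO(acac)2 and t-BuOOH in CH2Cl2 deliver oxygen from the side of the bound C8 alkoxide to give the (1R,10R)-1,10-epoxide of 27 F3. Mitsunobu esterification of F3 with 30 (PPh3, DIAD) then leads directly to 32.

**Step 12.** Facial discrimination may be poor, because the Z enone is twisted out of conjugation and the catalyst must tell an α-branched alkenyl group from an allylic methylene; conjugate reduction is a lesser risk. The fallback corrects C3 during the acylation. Setting out from 19, whatever 3R alcohol (5R)-3-{[(tert-butyldimethylsilyl)oxy]methyl}-5-[(1Z,3R,5E)-3-hydroxy-8-[(4-methoxybenzyl)oxy]-2,6-dimethylocta-1,5-dien-1-yl]furan-2(5H)-one F4 is formed is separated. It is esterified with inversion by a Mitsunobu reaction with 3-methylbutanoic acid (PPh3, DIAD) and rejoins the route at 21, while the 3S alcohol 20 is acylated as in step 13.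

**Step 5.** Low Z selectivity, loss of iodine from the ylide, or epimerisation of the α-oxygenated aldehyde may occur, since the iodo ylide is unstable and basic by-products accumulate. The fallback builds the haloalkene in two stereodefined stages. Setting out from 8, dibromo-olefination (CBr4, PPh3, CH2Cl2) gives (5S)-5-(2,2-dibromoethenyl)dihydrofuran-2(3H)-one F5. Negishi coupling with MeZnCl and Pd(PPh3)4 replaces only the bromine trans to the lactone carbon and gives (5S)-5-[(1Z)-2-bromoprop-1-en-1-yl]dihydrofuran-2(3H)-one F6. Copper-catalysed halogen exchange (CuI, N,N'-dimethylethane-1,2-diamine, NaI, dioxane, heat) proceeds with retention and rejoins the route at 9.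

## Further compounds

F1 | step 18 | (3aR,4R,6E,9S,10Z,11aR)-4-hydroxy-6,10-dimethyl-3-methylidene-2-oxo-2,3,3a,4,5,8,9,11a-octahydrocyclodeca[b]furan-9-yl 3-methylbutanoate (8R epimer of 27) | C=C1C(=O)O[C@@H]2/C=C(/C)[C@@H](OC(=O)CC(C)C)C/C=C(\C)C[C@@H](O)[C@@H]12
F2 | step 21 | C8 chloromethanesulfonate of 27 (8S) | C=C1C(=O)O[C@@H]2/C=C(/C)[C@@H](OC(=O)CC(C)C)C/C=C(\C)C[C@H](OS(=O)(=O)CCl)[C@@H]12
F3 | step 22 | (1R,10R)-1,10-epoxide of 27 (8S alcohol) | C=C1C(=O)O[C@@H]2/C=C(/C)[C@@H](OC(=O)CC(C)C)C[C@H]3O[C@]3(C)C[C@H](O)[C@@H]12
F4 | step 12 | (5R)-3-{[(tert-butyldimethylsilyl)oxy]methyl}-5-[(1Z,3R,5E)-3-hydroxy-8-[(4-methoxybenzyl)oxy]-2,6-dimethylocta-1,5-dien-1-yl]furan-2(5H)-one | O=C1C(CO[Si](C)(C)C(C)(C)C)=C[C@@H](/C=C(/C)[C@H](O)C/C=C(\C)CCOCc2ccc(OC)cc2)O1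
F5 | step 5 | (5S)-5-(2,2-dibromoethenyl)dihydrofuran-2(3H)-one | O=C1CC[C@@H](C=C(Br)Br)O1
F6 | step 5 | (5S)-5-[(1Z)-2-bromoprop-1-en-1-yl]dihydrofuran-2(3H)-one | O=C1CC[C@@H](/C=C(/C)Br)O1
A1 | alternative 1 | enal oxime precursor with a C1=C2 vinyl group, C8 TBS ether and C10 TES ether on the saturated lactone | O=C1C[C@H]([C@H](O[Si](C)(C)C(C)(C)C)C[C@@](C)(O[Si](CC)(CC)CC)C=C)[C@@H](/C=C(/C)C=NO)O1
A2 | alternative 1 | isoxazoline-bridged ten-membered lactone (N–O bridge from C3 to C1) | O=C1C[C@@H]2[C@H](O[Si](C)(C)C(C)(C)C)C[C@@](C)(O[Si](CC)(CC)CC)[C@@H]3CC(=NO3)/C(C)=C\[C@H]2O1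
A3 | alternative 2 | cis-anti-cis six-four-four tricyclic ketone with C4 methyl ester and C8 TBS ether (one diastereomer drawn) | O=C1C[C@H](O[Si](C)(C)C(C)(C)C)C[C@]2(C)[C@H]3CC[C@@]3(C(=O)OC)[C@H]12
A4 | alternative 2 | ten-membered dienone with E C1=C10, ring-cis C4=C5, C15 methyl ester and C8 TBS ether | O=C1/C=C(/C(=O)OC)CC/C=C(\C)C[C@@H](O[Si](C)(C)C(C)(C)C)C1
A5 | alternative 3 | eleven-membered cyclic sulfone with sulfur between C4 and C5 (C4 epimers) | C(c2ccc(OC)cc2)O[C@@H]1CS(=O)(=O)C(C)[C@@H](O[Si](C)(C)C(C)(C)C)C/C=C(\C)C[C@@H](O[Si](C(C)C)(C(C)C)C(C)C)[C@H]1CCOCc1ccc(OC)cc1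
A6 | alternative 3 | ten-membered 1(10)E,4Z-diene with C6 and C12 PMB ethers, C8 TIPS ether and C3 TBS ether | C(c2ccc(OC)cc2)O[C@@H]1/C=C(/C)[C@@H](O[Si](C)(C)C(C)(C)C)C/C=C(\C)C[C@@H](O[Si](C(C)C)(C(C)C)C(C)C)[C@H]1CCOCc1ccc(OC)cc1
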